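In a one-step world with equal charges, partner falls as charge / (1 + k × charge × time), and I carry that closed form into this chain.

* which flask leads in amount of bis adduct, in percent of the substrate charged ("all alike" within 1.5 percentage points) (Saturday's / Monday's / Wednesday's / Tuesday's / all alike)
* how much bis adduct is there at the end, in percent of the substrate charged: Saturday's
* how much bis adduct is there at the end, in percent of the substrate charged: Monday's
* how much bis adduct is there at the end, in percent of the substrate charged: Wednesday's
* how much bis adduct is there at the end, in percent of the substrate charged: Tuesday's

| flask | substrate | coupling partner | time | remark | temperature |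
|---|---|---|---|---|---|
| Saturday's | 5.0 × 10⁻⁴ M (fed, over 5.0 s) | 1.00 equiv | 6.0 s | the addition at 5 °C, then warmed to 25 °C; the feed brings no volume worth counting |  |
| Monday's | 5.0 × 10⁻⁴ M | 1.00 equiv (fed, over 5.0 s) | 6.0 s | all else is in the flask from the start; the feed brings no volume worth counting | 25 °C |
| Wednesday's | 5.0 × 10⁻⁴ M | 1.00 equiv | 6.0 s | everything together at the start at 5 °C, warmed to 25 °C at 5.0 s |  |
| Tuesday's | 5.0 × 10⁻⁴ M | 1.00 equiv | 6.0 s | everything together at the start | 25 °C |

- what is said of by-product includes crystals
- crystals is a solid; its amount is given per volume of the solution
- all constants are for 25 °C and move with temperature by the activation energies and enthalpies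

    substrate + coupling partner → first product + by-product (k1 = 1300 /M/s, Ea1 = 39.0 kJ/mol)
    substrate + coupling partner → other mono adduct + by-product (k2 = 57 /M/s, Ea2 = 38.0 kJ/mol)
    coupling partner + first product → bis adduct + by-product (k3 = 770 /M/s, Ea3 = 36.0 kJ/mol)
    coupling partner + other mono adduct → bis adduct + by-product (k4 = 190 /M/s, Ea4 = 42.0 kJ/mol)
    crystals ⇌ by-product, rate k5*(cs5 - [by-product]) while solid is left; crystals form when [by-product] > cs5 (cs5 = 0.40 mM, k5 = 7.2 /s)
    substrate ⇌ dormant form (K6 = 0.86, k6 = 0.48 /s, Ea6 = 73.0 kJ/mol, ΔH6 = −74.0 kJ/mol)
    (constants at 25 °C)

I start with Tuesday's, which holds one temperature. Let k be the sum of the constants of the two substrate steps, 1360 /M/s, so that 4.07 is k × charge × time. With the dormant form set aside, substrate stands above partner by the bis adduct, so partner falls at least as fast as the one-step law says. That gives a ceiling. The bis steps are slower than k, so partner's loss rate stays below k × charge × partner. That gives a floor.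

I call the time integral of partner concentration the exposure. Against exposure the coupling steps are pseudo-first-order, and with the dormant form set aside, bis adduct is what remains after substrate and the mono adducts are subtracted from the charge. The bracket below is reckoned in that way, so for Tuesday's as it stands it is an estimate, not a bound.

Ceiling on exposure, Tuesday's: ln(1 + x) / k = 1.20 mM·s

Floor on exposure, Tuesday's: (1 − exp(−x)) / k = 0.724 mM·s

Bis adduct at the ceiling: 32.9%

Bis adduct at the floor: 16.2%

The cold multiplies the bis step by 0.352, so Wednesday's clock counts 2.76 s of warm time against 6.0 s on Tuesday's. Saturday's and Monday's receive their fed reagent over 5.0 s. I commit to Tuesday's leading.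

The forecast names Tuesday's, with 11.5% for Saturday's, 15.5% for Monday's, 15% for Wednesday's and 25% for Tuesday's. Its ground is that “Tuesday's has the most of both at full rate for the full 6 s”. Its Tuesday's figure lies inside my bracket.

The simulation gives Tuesday's as the leader, with 11.3% for Saturday's, 15.5% for Monday's, 15.1% for Wednesday's and 24.7% for Tuesday's. Tuesday's stands inside the bracket, and the forecast holds. For Saturday's to move by 5 points, its partner charge has to stand at 0.707 equiv or 1.26 equiv.

Saturday's neighbour is charged with 4.00 equiv of coupling partner and ends with 61% of that charge, so I take partner's mean as halfway between the full charge and that remainder. Substrate fed at mid-feed sees 1.88 s of warm time. The exposure is then 3.03 mM·s, which is 2.52 times Tuesday's ceiling. The same formula, with the dormant form again set aside, gives 77.9% bis adduct. That neighbour of Saturday's holds 65.5% bis adduct at the end.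

The numbers were set for the occasion; the run is a simulation.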